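**Retrosynthetic overview**

1. The last C–C bond is lactone C3–CH2(ring B): the (S)-β-arylmethyl butyrolactone 24 is alkylated anti to its C4 substituent with benzyl bromide 38, then desilylated and debenzylated.
2. Structural feature carrying the strategy: the 2-aryl-3-(hydroxymethyl)-7-methoxy-2,3-dihydrobenzofuran (benzo ring C, furan atoms O1/C2/C3, guaiacyl ring D on C2) is a ring-contracted flavanone. Its C3–C3a bond arises by a 1,2-shift of flavanone ring carbon C4a from C4 to C3, and the old C4 becomes the carbon substituent on C3.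
3. The (2R)-flavanone 12 comes from chromone 8 and boronic acid 11 by rhodium/chiral-diene 1,4-addition; 8 comes from methyl vanillate by iodination, Stille acetylation and formamide-acetal annulation.
4. The ring A/ring B arm, an anti-(1S,2S)-1,2-diarylpropane-1,3-diol, comes from a magnesium-catalysed Evans anti-aldol of an arylacetyl imide (ring B) with O-benzylvanillin (ring A).
5. Ring order: rings A–D are aromatic from the start; pyranone ring (step 3), contracted to the furan ring (step 7), then the lactone ring (step 14).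

Key step: step 7

Assumption: the sense of induction in steps 6, 13 and 19 is assigned from the accepted models for each ligand or auxiliary; if a first run showed the opposite sense, the antipodal ligand or auxiliary would be used with no other change.

Abbreviation used in names: BF-5-yl = (2R,3S)-2-(4-benzyloxy-3-methoxyphenyl)-7-methoxy-3-[(triisopropylsilyloxy)methyl]-2,3-dihydro-1-benzofuran-5-yl.

**Route**

Step 1
Reactants: 1 methyl vanillate
Product: 2 methyl 4-hydroxy-3-iodo-5-methoxybenzoate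
Conditions: N-iodosuccinimide, CF3CO2H (cat.), MeCN, rt
Reagents that add atoms: N-iodosuccinimide O=C1CCC(=O)N1I
Why: Electrophilic aromatic iodination; the phenol directs ortho and its para position is blocked by the ester, so only C5 reacts.

Step 2
Reactants: 2 methyl 4-hydroxy-3-iodo-5-methoxybenzoate; 3 tributyl(1-ethoxyvinyl)stannane
Product: 5 methyl 3-acetyl-4-hydroxy-5-methoxybenzoate, via aryl enol ether 4 (not isolated)
Conditions: PdCl2(PPh3)2 (3 mol%), dioxane, 100 °C; then 2 M HCl, rt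
Reagents that add atoms: water O
Why: Stille coupling with an acetyl-anion equivalent followed by enol ether hydrolysis installs the ortho-acetyl group without the strong Lewis acid a Fries shift would need on this ester-deactivated guaiacol, which would cleave the neighbouring methyl ether.

Step 3
Reactants: 5 methyl 3-acetyl-4-hydroxy-5-methoxybenzoate; 6 N,N-dimethylformamide dimethyl acetal
Product: 8 methyl 8-methoxy-4-oxo-4H-chromene-6-carboxylate, via enaminone 7 (not isolated)
Conditions: 6, toluene, 100 °C; then conc. HCl, CH2Cl2, 40 °C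
Reagents that add atoms: none
Why: Enaminone formation at the acetyl methyl group, then acid-promoted addition of the phenol to the β-carbon and loss of dimethylamine (standard chromone synthesis from an ortho-hydroxyacetophenone).

Step 4
Reactants: 9 4-bromo-2-methoxyphenol
Product: 10 4-bromo-2-methoxyphenyl pivalate
Conditions: t-BuCOCl, Et3N, DMAP (cat.), CH2Cl2, 0 °C to rt
Reagents that add atoms: pivaloyl chloride CC(C)(C)C(Cl)=O
Why: O-acylation of the phenol; the hindered, electron-withdrawing ester is chosen for its role in step 7.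

Step 5
Reactants: 10 4-bromo-2-methoxyphenyl pivalate
Product: 11 [3-methoxy-4-(pivaloyloxy)phenyl]boronic acid
Conditions: B2(OH)4, PdCl(XPhos)(2'-aminobiphenyl-2-yl) (second-generation XPhos palladacycle, 1 mol%), XPhos (2 mol%), KOAc, EtOH, 80 °C
Reagents that add atoms: tetrahydroxydiboron OB(O)B(O)O
Why: Miyaura-type palladium-catalysed borylation with tetrahydroxydiboron gives the free boronic acid directly under conditions that leave the pivalate alone.

Step 6
Reactants: 8 methyl 8-methoxy-4-oxo-4H-chromene-6-carboxylate; 11 [3-methoxy-4-(pivaloyloxy)phenyl]boronic acid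
Product: 12 methyl (2R)-8-methoxy-2-[3-methoxy-4-(pivaloyloxy)phenyl]-4-oxochromane-6-carboxylate
Conditions: [RhCl(C2H4)2]2 (2.5 mol%), (R,R)-Ph-bod [(1R,4R)-2,5-diphenylbicyclo[2.2.2]octa-2,5-diene, 5.5 mol%], KOH (10 mol%), dioxane/H2O 10:1, 40 °C
Reagents that add atoms: none
Why: Hayashi–Miyaura rhodium-catalysed asymmetric 1,4-addition to the chromone, with the C2-symmetric diene selecting the enone face that gives 2R; the ethylene complex is the rhodium source because its ligands are fully displaced by the chiral diene (a cod complex would keep an achiral diene and run a racemic background reaction), and the nearly neutral medium should keep the pivalate on and the flavanone ring closed.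

Step 7
Reactants: 12 methyl (2R)-8-methoxy-2-[3-methoxy-4-(pivaloyloxy)phenyl]-4-oxochromane-6-carboxylate
Product: 14 dimethyl (2R,3R)-7-methoxy-2-[3-methoxy-4-(pivaloyloxy)phenyl]-2,3-dihydro-1-benzofuran-3,5-dicarboxylate (2,3-trans), via methyl enol ether 13 (not isolated)
Conditions: PhI(OAc)2 (1.2 equiv), conc. H2SO4 (1.5 equiv), HC(OMe)3, rt; aq. NaHCO3 work-up
Reagents that add atoms: trimethyl orthoformate COC(OC)OC; water O
Why: Acid and orthoformate turn the C4 ketone into methyl enol ether 13, PhI(OAc)2 adds at C3 on the face away from the equatorial C2 aryl and methanol caps C4 as the dimethyl ketal, which leaves the C3–I bond equatorial and antiperiplanar to the C4–C4a ring bond. Ring carbon C4a, made electron-rich by the ring oxygen on the neighbouring C8a, then shifts from C4 to C3 through a bridged phenonium ion as iodobenzene leaves, and the dimethoxycarbenium ion at the old C4 is hydrolysed to the methyl ester on work-up; the closest known reaction is exactly this oxidative ring contraction of flavanones to methyl 2-aryl-2,3-dihydrobenzofuran-3-carboxylates by trivalent iodine reagents or Tl(NO3)3. The furan ring is therefore closed by a 1,2-aryl shift that contracts the pyranone (new C3–C4a bond), not by cyclisation of an open chain. The new C3 centre is set by inversion at C3 in the trans-diequatorial iodane, so it is relayed from the untouched C2 centre and should come out 2,3-trans (descriptor 3R while C3 carries CO2Me). The step needs migration of C4a rather than of the C2 aryl (isoflavone path) or simple dehydrogenation (flavone), and C2 must survive the acid: the C4 ketal and the equatorial iodane favour the ring bond, while the pivalate makes ring D a poor migrating group, shields it from the oxidant and disfavours ionisation of the C2–O bond. Any cis ester can be converged on the trans isomer by brief treatment with catalytic NaOMe in MeOH.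

Step 8
Reactants: 14 dimethyl (2R,3R)-7-methoxy-2-[3-methoxy-4-(pivaloyloxy)phenyl]-2,3-dihydro-1-benzofuran-3,5-dicarboxylate
Product: 15 4-[(2R,3S)-3,5-bis(hydroxymethyl)-7-methoxy-2,3-dihydro-1-benzofuran-2-yl]-2-methoxyphenol
Conditions: LiAlH4, THF, 0 °C (ester added to the hydride); aq. potassium sodium tartrate
Reagents that add atoms: none
Why: Hydride reduction of both methyl esters with reductive removal of the pivalate; no bond at C2 or C3 is broken, so the trans geometry is kept and only the C3 descriptor changes (R to S) because CH2OH ranks below C2.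

Step 9
Reactants: 15 4-[(2R,3S)-3,5-bis(hydroxymethyl)-7-methoxy-2,3-dihydro-1-benzofuran-2-yl]-2-methoxyphenol
Product: 16 [(2R,3S)-2-(4-benzyloxy-3-methoxyphenyl)-7-methoxy-2,3-dihydro-1-benzofuran-3,5-diyl]dimethanol
Conditions: BnBr (1.05 equiv), K2CO3, acetone, rt
Reagents that add atoms: benzyl bromide BrCc1ccccc1
Why: Williamson etherification; only the phenol is deprotonated by carbonate, so the two primary alcohols stay free.

Step 10
Reactants: 16 [(2R,3S)-2-(4-benzyloxy-3-methoxyphenyl)-7-methoxy-2,3-dihydro-1-benzofuran-3,5-diyl]dimethanol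
Product: 17 (2R,3S)-2-(4-benzyloxy-3-methoxyphenyl)-3-(hydroxymethyl)-7-methoxy-2,3-dihydro-1-benzofuran-5-carbaldehyde
Conditions: activated MnO2, CH2Cl2, rt
Reagents that add atoms: none
Why: Chemoselective MnO2 oxidation of the benzylic alcohol; the aliphatic C3 hydroxymethyl group is not oxidised.

Step 11
Reactants: 17 (2R,3S)-2-(4-benzyloxy-3-methoxyphenyl)-3-(hydroxymethyl)-7-methoxy-2,3-dihydro-1-benzofuran-5-carbaldehyde
Product: 18 (2R,3S)-2-(4-benzyloxy-3-methoxyphenyl)-7-methoxy-3-[(triisopropylsilyloxy)methyl]-2,3-dihydro-1-benzofuran-5-carbaldehyde (BF-5-yl carbaldehyde)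
Conditions: i-Pr3SiCl, imidazole, DMF, rt
Reagents that add atoms: triisopropylsilyl chloride CC(C)[Si](Cl)(C(C)C)C(C)C
Why: Silylation of the primary alcohol with a group that tolerates alkoxide, borohydride, mild acid and amide base and leaves with fluoride at the end.

Step 12
Reactants: 18 BF-5-yl carbaldehyde; 19 dimethyl succinate
Product: 21 (E)-3-(methoxycarbonyl)-4-(BF-5-yl)but-3-enoic acid, via paraconic lactone ester 20 (not isolated)
Conditions: t-BuOK, t-BuOH, 50 °C; then 1 M HCl (0 °C) to pH 3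
Reagents that add atoms: none
Why: Stobbe condensation: aldol addition of the succinate enolate, lactonisation to 20 and E1cB opening give the E half-ester with the acid and ester already differentiated.

Step 13
Reactants: 21 (E)-3-(methoxycarbonyl)-4-(BF-5-yl)but-3-enoic acid
Product: 22 (3S)-3-(methoxycarbonyl)-4-(BF-5-yl)butanoic acid
Conditions: [Rh(cod)((R,R)-Et-DuPhos)]BF4 (1 mol%), H2 (5 atm), NaOMe (10 mol%), MeOH, rt
Reagents that add atoms: none
Why: Rhodium–bisphosphine asymmetric hydrogenation of an itaconate-type half-ester; the carboxylate and the alkene chelate rhodium and the ligand sets the new centre (S), while the homogeneous catalyst leaves the benzyl ether untouched.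

Step 14
Reactants: 22 (3S)-3-(methoxycarbonyl)-4-(BF-5-yl)butanoic acid
Product: 24 (4S)-4-[(BF-5-yl)methyl]oxolan-2-one, via hydroxy acid 23 (not isolated)
Conditions: KOH (1 equiv), EtOH; CaCl2, NaBH4, −10 °C to rt; 1 M HCl to pH 3; then PPTS (cat.), toluene, 60 °C
Reagents that add atoms: none
Why: Ca(BH4)2 reduces the ester but not the carboxylate, and the γ-hydroxy acid lactonises on mild acid treatment; the stereocentre is not involved.

Step 15
Reactants: 2 methyl 4-hydroxy-3-iodo-5-methoxybenzoate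
Product: 25 methyl 4-(benzyloxy)-3-iodo-5-methoxybenzoate
Conditions: BnBr, K2CO3, DMF, 60 °C
Reagents that add atoms: benzyl bromide BrCc1ccccc1
Why: Williamson etherification of the hindered phenol; the benzyl ether stays to the last step.

Step 16
Reactants: 25 methyl 4-(benzyloxy)-3-iodo-5-methoxybenzoate; 26 (2-tert-butoxy-2-oxoethyl)zinc bromide
Product: 27 tert-butyl 2-[2-(benzyloxy)-3-methoxy-5-(methoxycarbonyl)phenyl]acetate
Conditions: Pd(dba)2 (2 mol%), Q-Phos (2 mol%), THF, rt to 50 °C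
Reagents that add atoms: none
Why: Negishi-type palladium-catalysed coupling of a Reformatsky reagent (α-arylation of a zinc ester enolate), which tolerates the methyl benzoate.

Step 17
Reactants: 27 tert-butyl 2-[2-(benzyloxy)-3-methoxy-5-(methoxycarbonyl)phenyl]acetate
Product: 28 2-[2-(benzyloxy)-3-methoxy-5-(methoxycarbonyl)phenyl]acetic acid
Conditions: CF3CO2H/CH2Cl2 1:3, 0 °C to rt
Reagents that add atoms: none
Why: Acidolysis of the tert-butyl ester (loss of isobutene), selective over the methyl ester and the aryl benzyl ether.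

Step 18
Reactants: 28 2-[2-(benzyloxy)-3-methoxy-5-(methoxycarbonyl)phenyl]acetic acid; 29 (S)-4-benzyloxazolidin-2-one
Product: 31 methyl 4-(benzyloxy)-3-{2-[(4S)-4-benzyl-2-oxooxazolidin-3-yl]-2-oxoethyl}-5-methoxybenzoate, via mixed pivalic anhydride 30 (not isolated)
Conditions: t-BuCOCl, Et3N, THF, −20 °C; then 29, LiCl, rt
Reagents that add atoms: none
Why: N-acylation of the oxazolidinone through the mixed anhydride under LiCl/Et3N, which avoids strong base next to the acidic arylacetyl position.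

Step 19
Reactants: 31 methyl 4-(benzyloxy)-3-{2-[(4S)-4-benzyl-2-oxooxazolidin-3-yl]-2-oxoethyl}-5-methoxybenzoate; 32 4-(benzyloxy)-3-methoxybenzaldehyde
Product: 33 methyl 4-(benzyloxy)-3-[(1S,2R)-3-[(4S)-4-benzyl-2-oxooxazolidin-3-yl]-1-(4-benzyloxy-3-methoxyphenyl)-3-oxo-1-(trimethylsilyloxy)propan-2-yl]-5-methoxybenzoate (anti adduct; 2′R,3′S in the acyl chain)
Conditions: MgCl2 (20 mol%), Et3N (2 equiv), Me3SiCl (1.5 equiv), EtOAc, rt
Reagents that add atoms: chlorotrimethylsilane C[Si](C)(C)Cl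
Why: Evans magnesium-halide-catalysed anti-aldol: soft enolisation gives the chelated Z magnesium enolate, the non-enolisable aryl aldehyde adds on the face away from the auxiliary benzyl through a boat transition state to give the anti adduct, and silylation of the aldolate releases MgCl2 and blocks retro-aldol, so both new centres are set by the (S)-auxiliary.

Step 20
Reactants: 33 anti-aldol trimethylsilyl ether
Product: 35 methyl 4-(benzyloxy)-3-[(1S,2S)-1-(4-benzyloxy-3-methoxyphenyl)-1,3-dihydroxypropan-2-yl]-5-methoxybenzoate, via trimethylsilyl ether alcohol 34 (not isolated)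
Conditions: LiBH4 (2 equiv), MeOH (2 equiv), THF, 0 °C; then K2CO3, MeOH, 0 °C
Reagents that add atoms: none
Why: Reductive cleavage of the imide by LiBH4, which is much faster than reduction of the electron-rich methyl benzoate, followed by methanolysis of the silyl ether; keeping the β-oxygen silylated during the reduction prevents retro-aldol, and the descriptor at C2 changes only because of ranking.

Step 21
Reactants: 35 methyl 4-(benzyloxy)-3-[(1S,2S)-1-(4-benzyloxy-3-methoxyphenyl)-1,3-dihydroxypropan-2-yl]-5-methoxybenzoate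
Product: 36 methyl 4-(benzyloxy)-3-[(1S,2S)-1-(4-benzyloxy-3-methoxyphenyl)-1,3-bis(tert-butyldimethylsilyloxy)propan-2-yl]-5-methoxybenzoate
Conditions: t-BuMe2SiOTf (2.5 equiv), 2,6-lutidine, CH2Cl2, −78 to 0 °C
Reagents that add atoms: tert-butyldimethylsilyl triflate CC(C)(C)[Si](C)(C)OS(=O)(=O)C(F)(F)F
Why: Silylation of both hydroxyl groups under basic conditions that cannot ionise the electron-rich benzylic carbinol.

Step 22
Reactants: 36 bis-silyl ether methyl ester
Product: 37 {4-(benzyloxy)-3-[(1S,2S)-1-(4-benzyloxy-3-methoxyphenyl)-1,3-bis(tert-butyldimethylsilyloxy)propan-2-yl]-5-methoxyphenyl}methanol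
Conditions: i-Bu2AlH (2.5 equiv), CH2Cl2, −78 to 0 °C; aq. potassium sodium tartrate
Reagents that add atoms: none
Why: Hydride reduction of the benzoate to the benzylic alcohol; silyl and benzyl ethers are inert.

Step 23
Reactants: 37 benzylic alcohol
Product: 38 1-(benzyloxy)-2-[(1S,2S)-1-(4-benzyloxy-3-methoxyphenyl)-1,3-bis(tert-butyldimethylsilyloxy)propan-2-yl]-4-(bromomethyl)-6-methoxybenzene
Conditions: CBr4, PPh3, 2,6-lutidine, CH2Cl2, 0 °C; used at once
Reagents that add atoms: carbon tetrabromide BrC(Br)(Br)Br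
Why: Appel bromination under neutral conditions, which spares the silyl ethers; the electron-rich benzyl bromide is not stored.

Step 24
Reactants: 24 (4S)-4-[(BF-5-yl)methyl]oxolan-2-one; 38 benzyl bromide
Product: 39 (3S,4S)-3-{[4-(benzyloxy)-3-[(1S,2S)-1-(4-benzyloxy-3-methoxyphenyl)-1,3-bis(tert-butyldimethylsilyloxy)propan-2-yl]-5-methoxyphenyl]methyl}-4-[(BF-5-yl)methyl]oxolan-2-one
Conditions: LiN(SiMe3)2 (1.05 equiv), THF, −78 °C; then 38, DMPU, −78 to −40 °C
Reagents that add atoms: none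
Why: Alkylation of the lactone lithium enolate; the electrophile enters anti to the C4 arylmethyl group, which sets C3 as S and gives the trans-3,4-disubstituted lactone as in dibenzylbutyrolactone lignan syntheses.

Step 25
Reactants: 39 fully protected lactone
Product: 40 (3S,4S)-3-{[4-(benzyloxy)-3-[(1S,2S)-1-(4-benzyloxy-3-methoxyphenyl)-1,3-dihydroxypropan-2-yl]-5-methoxyphenyl]methyl}-4-{[(2R,3S)-2-(4-benzyloxy-3-methoxyphenyl)-3-(hydroxymethyl)-7-methoxy-2,3-dihydro-1-benzofuran-5-yl]methyl}oxolan-2-one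
Conditions: Bu4NF (4 equiv), AcOH (4 equiv), THF, rt to 40 °C
Reagents that add atoms: none
Why: Buffered fluoride desilylation of all three silyl ethers while the phenols are still benzylated, so no phenoxide can expel the benzylic oxygen as a quinone methide.

Step 26
Reactants: 40 tris-benzyl ether
Product: 41 CNP0186558.3, (3S,4S)-3-{[4-hydroxy-3-[(1S,2S)-1,3-dihydroxy-1-(4-hydroxy-3-methoxyphenyl)propan-2-yl]-5-methoxyphenyl]methyl}-4-{[(2R,3S)-2-(4-hydroxy-3-methoxyphenyl)-3-(hydroxymethyl)-7-methoxy-2,3-dihydro-1-benzofuran-5-yl]methyl}oxolan-2-one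
Conditions: H2 (1 atm), 10% Pd/C, EtOAc/EtOH, rt, stopped at full debenzylation
Reagents that add atoms: none
Why: Neutral hydrogenolysis of the three aryl benzyl ethers, which is much faster than hydrogenolysis of the benzylic alcohol or the benzylic ring ether; no acid is used, so the arm cannot cyclise onto the ring B phenol.

**Compound list**

1 | methyl vanillate | COC(=O)c1ccc(O)c(OC)c1 | starting material
2 | methyl 4-hydroxy-3-iodo-5-methoxybenzoate | COC(=O)c1cc(I)c(O)c(OC)c1 | intermediate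
3 | tributyl(1-ethoxyvinyl)stannane | CCCC[Sn](CCCC)(CCCC)C(=C)OCC | starting material
4 | methyl 3-(1-ethoxyvinyl)-4-hydroxy-5-methoxybenzoate | CCOC(=C)c1cc(C(=O)OC)cc(OC)c1O | intermediate
5 | methyl 3-acetyl-4-hydroxy-5-methoxybenzoate | COC(=O)c1cc(OC)c(O)c(C(C)=O)c1 | intermediate
6 | N,N-dimethylformamide dimethyl acetal | COC(OC)N(C)C | starting material
7 | methyl 3-[(E)-3-(dimethylamino)prop-2-enoyl]-4-hydroxy-5-methoxybenzoate | COC(=O)c1cc(OC)c(O)c(C(=O)/C=C/N(C)C)c1 | intermediate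
8 | methyl 8-methoxy-4-oxo-4H-chromene-6-carboxylate | COC(=O)c1cc(OC)c2occc(=O)c2c1 | intermediate
9 | 4-bromo-2-methoxyphenol | COc1cc(Br)ccc1O | starting material
10 | 4-bromo-2-methoxyphenyl pivalate | COc1cc(Br)ccc1OC(=O)C(C)(C)C | intermediate
11 | [3-methoxy-4-(pivaloyloxy)phenyl]boronic acid | COc1cc(B(O)O)ccc1OC(=O)C(C)(C)C | intermediate
12 | methyl (2R)-8-methoxy-2-[3-methoxy-4-(pivaloyloxy)phenyl]-4-oxochromane-6-carboxylate | COC(=O)c1cc(OC)c2c(c1)C(=O)C[C@H](c1ccc(OC(=O)C(C)(C)C)c(OC)c1)O2 | intermediate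
13 | methyl (2R)-4,8-dimethoxy-2-[3-methoxy-4-(pivaloyloxy)phenyl]-2H-chromene-6-carboxylate | COC(=O)c1cc(OC)c2c(c1)C(OC)=C[C@H](c1ccc(OC(=O)C(C)(C)C)c(OC)c1)O2 | intermediate
14 | dimethyl (2R,3R)-7-methoxy-2-[3-methoxy-4-(pivaloyloxy)phenyl]-2,3-dihydro-1-benzofuran-3,5-dicarboxylate (trans) | COC(=O)c1cc(OC)c2c(c1)[C@@H](C(=O)OC)[C@H](c1ccc(OC(=O)C(C)(C)C)c(OC)c1)O2 | intermediate
15 | 4-[(2R,3S)-3,5-bis(hydroxymethyl)-7-methoxy-2,3-dihydro-1-benzofuran-2-yl]-2-methoxyphenol | OCc1cc(OC)c2c(c1)[C@@H](CO)[C@H](c1ccc(O)c(OC)c1)O2 | intermediate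
16 | [(2R,3S)-2-(4-benzyloxy-3-methoxyphenyl)-7-methoxy-2,3-dihydro-1-benzofuran-3,5-diyl]dimethanol | OCc1cc(OC)c2c(c1)[C@@H](CO)[C@H](c1ccc(OCc3ccccc3)c(OC)c1)O2 | intermediate
17 | (2R,3S)-2-(4-benzyloxy-3-methoxyphenyl)-3-(hydroxymethyl)-7-methoxy-2,3-dihydro-1-benzofuran-5-carbaldehyde | O=Cc1cc(OC)c2c(c1)[C@@H](CO)[C@H](c1ccc(OCc3ccccc3)c(OC)c1)O2 | intermediate
18 | (2R,3S)-2-(4-benzyloxy-3-methoxyphenyl)-7-methoxy-3-[(triisopropylsilyloxy)methyl]-2,3-dihydro-1-benzofuran-5-carbaldehyde | O=Cc1cc(OC)c2c(c1)[C@@H](CO[Si](C(C)C)(C(C)C)C(C)C)[C@H](c1ccc(OCc3ccccc3)c(OC)c1)O2 | intermediate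
19 | dimethyl succinate | COC(=O)CCC(=O)OC | starting material
20 | methyl 2-(BF-5-yl)-5-oxooxolane-3-carboxylate (isomer mixture at the two lactone carbons) | COC(=O)C1CC(=O)OC1c1cc(OC)c2c(c1)[C@@H](CO[Si](C(C)C)(C(C)C)C(C)C)[C@H](c1ccc(OCc3ccccc3)c(OC)c1)O2 | intermediate
21 | (E)-3-(methoxycarbonyl)-4-(BF-5-yl)but-3-enoic acid | OC(=O)C/C(C(=O)OC)=C\c1cc(OC)c2c(c1)[C@@H](CO[Si](C(C)C)(C(C)C)C(C)C)[C@H](c1ccc(OCc3ccccc3)c(OC)c1)O2 | intermediate
22 | (3S)-3-(methoxycarbonyl)-4-(BF-5-yl)butanoic acid | COC(=O)[C@H](CC(O)=O)Cc1cc(OC)c2c(c1)[C@@H](CO[Si](C(C)C)(C(C)C)C(C)C)[C@H](c1ccc(OCc3ccccc3)c(OC)c1)O2 | intermediate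
23 | (3S)-3-(hydroxymethyl)-4-(BF-5-yl)butanoic acid | OC[C@H](CC(O)=O)Cc1cc(OC)c2c(c1)[C@@H](CO[Si](C(C)C)(C(C)C)C(C)C)[C@H](c1ccc(OCc3ccccc3)c(OC)c1)O2 | intermediate
24 | (4S)-4-[(BF-5-yl)methyl]oxolan-2-one | C1C(=O)OC[C@H]1Cc1cc(OC)c2c(c1)[C@@H](CO[Si](C(C)C)(C(C)C)C(C)C)[C@H](c1ccc(OCc3ccccc3)c(OC)c1)O2 | intermediate
25 | methyl 4-(benzyloxy)-3-iodo-5-methoxybenzoate | COC(=O)c1cc(I)c(OCc2ccccc2)c(OC)c1 | intermediate
26 | (2-tert-butoxy-2-oxoethyl)zinc bromide | CC(C)(C)OC(=O)C[Zn]Br | starting material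
27 | tert-butyl 2-[2-(benzyloxy)-3-methoxy-5-(methoxycarbonyl)phenyl]acetate | COC(=O)c1cc(CC(=O)OC(C)(C)C)c(OCc2ccccc2)c(OC)c1 | intermediate
28 | 2-[2-(benzyloxy)-3-methoxy-5-(methoxycarbonyl)phenyl]acetic acid | COC(=O)c1cc(CC(O)=O)c(OCc2ccccc2)c(OC)c1 | intermediate
29 | (S)-4-benzyloxazolidin-2-one | O=C1OC[C@H](Cc2ccccc2)N1 | starting material
30 | 2-[2-(benzyloxy)-3-methoxy-5-(methoxycarbonyl)phenyl]acetic pivalic anhydride | COC(=O)c1cc(CC(=O)OC(=O)C(C)(C)C)c(OCc2ccccc2)c(OC)c1 | intermediate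
31 | methyl 4-(benzyloxy)-3-{2-[(4S)-4-benzyl-2-oxooxazolidin-3-yl]-2-oxoethyl}-5-methoxybenzoate | COC(=O)c1cc(CC(=O)N2[C@@H](Cc3ccccc3)COC2=O)c(OCc2ccccc2)c(OC)c1 | intermediate
32 | 4-(benzyloxy)-3-methoxybenzaldehyde | COc1cc(C=O)ccc1OCc1ccccc1 | starting material
33 | methyl 4-(benzyloxy)-3-[(1S,2R)-3-[(4S)-4-benzyl-2-oxooxazolidin-3-yl]-1-(4-benzyloxy-3-methoxyphenyl)-3-oxo-1-(trimethylsilyloxy)propan-2-yl]-5-methoxybenzoate | COc1cc([C@@H](O[Si](C)(C)C)[C@H](C(=O)N2[C@@H](Cc3ccccc3)COC2=O)c2cc(C(=O)OC)cc(OC)c2OCc2ccccc2)ccc1OCc1ccccc1 | intermediate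
34 | methyl 4-(benzyloxy)-3-[(1S,2S)-1-(4-benzyloxy-3-methoxyphenyl)-3-hydroxy-1-(trimethylsilyloxy)propan-2-yl]-5-methoxybenzoate | COc1cc([C@@H](O[Si](C)(C)C)[C@H](CO)c2cc(C(=O)OC)cc(OC)c2OCc2ccccc2)ccc1OCc1ccccc1 | intermediate
35 | methyl 4-(benzyloxy)-3-[(1S,2S)-1-(4-benzyloxy-3-methoxyphenyl)-1,3-dihydroxypropan-2-yl]-5-methoxybenzoate | COc1cc([C@@H](O)[C@H](CO)c2cc(C(=O)OC)cc(OC)c2OCc2ccccc2)ccc1OCc1ccccc1 | intermediate
36 | methyl 4-(benzyloxy)-3-[(1S,2S)-1-(4-benzyloxy-3-methoxyphenyl)-1,3-bis(tert-butyldimethylsilyloxy)propan-2-yl]-5-methoxybenzoate | COc1cc([C@@H](O[Si](C)(C)C(C)(C)C)[C@H](CO[Si](C)(C)C(C)(C)C)c2cc(C(=O)OC)cc(OC)c2OCc2ccccc2)ccc1OCc1ccccc1 | intermediate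
37 | {4-(benzyloxy)-3-[(1S,2S)-1-(4-benzyloxy-3-methoxyphenyl)-1,3-bis(tert-butyldimethylsilyloxy)propan-2-yl]-5-methoxyphenyl}methanol | COc1cc([C@@H](O[Si](C)(C)C(C)(C)C)[C@H](CO[Si](C)(C)C(C)(C)C)c2cc(CO)cc(OC)c2OCc2ccccc2)ccc1OCc1ccccc1 | intermediate
38 | 1-(benzyloxy)-2-[(1S,2S)-1-(4-benzyloxy-3-methoxyphenyl)-1,3-bis(tert-butyldimethylsilyloxy)propan-2-yl]-4-(bromomethyl)-6-methoxybenzene | COc1cc([C@@H](O[Si](C)(C)C(C)(C)C)[C@H](CO[Si](C)(C)C(C)(C)C)c2cc(CBr)cc(OC)c2OCc2ccccc2)ccc1OCc1ccccc1 | intermediate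
39 | (3S,4S)-3-{[4-(benzyloxy)-3-[(1S,2S)-1-(4-benzyloxy-3-methoxyphenyl)-1,3-bis(tert-butyldimethylsilyloxy)propan-2-yl]-5-methoxyphenyl]methyl}-4-[(BF-5-yl)methyl]oxolan-2-one | COc1cc([C@@H](O[Si](C)(C)C(C)(C)C)[C@H](CO[Si](C)(C)C(C)(C)C)c2cc(C[C@@H]3C(=O)OC[C@H]3Cc3cc(OC)c4c(c3)[C@@H](CO[Si](C(C)C)(C(C)C)C(C)C)[C@H](c3ccc(OCc5ccccc5)c(OC)c3)O4)cc(OC)c2OCc2ccccc2)ccc1OCc1ccccc1 | intermediate
40 | (3S,4S)-3-{[4-(benzyloxy)-3-[(1S,2S)-1-(4-benzyloxy-3-methoxyphenyl)-1,3-dihydroxypropan-2-yl]-5-methoxyphenyl]methyl}-4-{[(2R,3S)-2-(4-benzyloxy-3-methoxyphenyl)-3-(hydroxymethyl)-7-methoxy-2,3-dihydro-1-benzofuran-5-yl]methyl}oxolan-2-one | COc1cc([C@@H](O)[C@H](CO)c2cc(C[C@@H]3C(=O)OC[C@H]3Cc3cc(OC)c4c(c3)[C@@H](CO)[C@H](c3ccc(OCc5ccccc5)c(OC)c3)O4)cc(OC)c2OCc2ccccc2)ccc1OCc1ccccc1 | intermediate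
41 | CNP0186558.3 | COc1cc([C@@H](O)[C@H](CO)c2cc(C[C@@H]3C(=O)OC[C@H]3Cc3cc(OC)c4c(c3)[C@@H](CO)[C@H](c3ccc(O)c(OC)c3)O4)cc(OC)c2O)ccc1O | target

**Step count and risks**

Total steps: 26. Longest linear sequence: 15 steps (1, 2, 3, 6, 7, 8, 9, 10, 11, 12, 13, 14, 24, 25, 26, from methyl vanillate).

Steps most likely to fail:

Step 7. The aryl shift may lose selectivity (migration of the C2 aryl to the isoflavone, dehydrogenation to the flavone), and acid-promoted opening of the pyranone may erode the C2 configuration. Fallback, from 12 back to 14: the same ring contraction through a Wolff rearrangement instead of an iodonium-induced shift. Flavanone 12 is enolised with LiN(SiMe3)2 at −78 °C and acylated with CF3CO2CH2CF3 to the 3-trifluoroacetyl flavanone F1. Detrifluoroacetylative diazo transfer (MsN3, Et3N, MeCN) gives the 3-diazo flavanone F2. Photolysis in methanol makes C4a migrate to the carbene carbon C3, and methanol traps the ring-contracted ketene, mainly as the cis ester F3 (protonation anti to the aryl). Catalytic NaOMe in MeOH epimerises F3 at C3 to 14.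

Step 19. With the α-aryl enolate the aldol addition is readily reversible, so retro-aldol before silylation may lower the anti/syn ratio or the facial selectivity, and the ortho-benzyloxy group may slow the addition. Fallback, from 28 back to 36: C8 is set by the boron syn-aldol and C7 is corrected by oxidation and reagent-controlled reduction. Acid 28 is coupled (as in step 18) to (R)-4-benzyloxazolidin-2-one to give the (R)-imide F4. Bu2BOTf/i-Pr2NEt aldol with 32 gives the Evans syn adduct F5 (2′R,3′R: C8 correct, C7 epimeric). LiBH4 gives the syn diol F6, and t-BuMe2SiCl/imidazole protects the primary alcohol to give silyl ether F7. Dess–Martin oxidation gives the aryl ketone F8. Me-CBS oxazaborolidine, as the single enantiomer required, with BH3·SMe2 at −30 °C reduces it to the (1S) alcohol F9, and t-BuMe2SiOTf/2,6-lutidine converts F9 into 36.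

Step 6. Addition to the vinylogous ester may be slow, the boronic acid may protodeboronate, or the enantioselectivity may be insufficient. Fallback, from 8 and 11 back to 12: the flavanone is made racemic and resolved kinetically. 8 and 11 are coupled with achiral [Rh(OH)(cod)]2 in dioxane/H2O to give the racemic flavanone F10. Asymmetric transfer hydrogenation with RuCl(p-cymene)[(S,S)-TsDPEN] and HCO2H/Et3N reduces the (2S) ketone selectively to the cis-(2S,4S)-flavan-4-ol F11. The unreacted (2R)-ketone 12 is separated by chromatography and continues in step 7.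

**Further compounds**

F1 | step 7 | methyl (2R)-8-methoxy-2-[3-methoxy-4-(pivaloyloxy)phenyl]-4-oxo-3-(trifluoroacetyl)chromane-6-carboxylate | COC(=O)c1cc(OC)c2c(c1)C(=O)C(C(=O)C(F)(F)F)[C@H](c1ccc(OC(=O)C(C)(C)C)c(OC)c1)O2
F2 | step 7 | methyl (2S)-3-diazo-8-methoxy-2-[3-methoxy-4-(pivaloyloxy)phenyl]-4-oxochromane-6-carboxylate | COC(=O)c1cc(OC)c2c(c1)C(=O)C(=[N+]=[N-])[C@H](c1ccc(OC(=O)C(C)(C)C)c(OC)c1)O2
F3 | step 7 | dimethyl (2R,3S)-7-methoxy-2-[3-methoxy-4-(pivaloyloxy)phenyl]-2,3-dihydro-1-benzofuran-3,5-dicarboxylate (cis) | COC(=O)c1cc(OC)c2c(c1)[C@H](C(=O)OC)[C@H](c1ccc(OC(=O)C(C)(C)C)c(OC)c1)O2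
F4 | step 19 | methyl 4-(benzyloxy)-3-{2-[(4R)-4-benzyl-2-oxooxazolidin-3-yl]-2-oxoethyl}-5-methoxybenzoate | COC(=O)c1cc(CC(=O)N2[C@H](Cc3ccccc3)COC2=O)c(OCc2ccccc2)c(OC)c1
F5 | step 19 | methyl 4-(benzyloxy)-3-[(1R,2R)-3-[(4R)-4-benzyl-2-oxooxazolidin-3-yl]-1-(4-benzyloxy-3-methoxyphenyl)-1-hydroxy-3-oxopropan-2-yl]-5-methoxybenzoate (syn adduct) | COc1cc([C@H](O)[C@H](C(=O)N2[C@H](Cc3ccccc3)COC2=O)c2cc(C(=O)OC)cc(OC)c2OCc2ccccc2)ccc1OCc1ccccc1
F6 | step 19 | methyl 4-(benzyloxy)-3-[(1R,2S)-1-(4-benzyloxy-3-methoxyphenyl)-1,3-dihydroxypropan-2-yl]-5-methoxybenzoate | COc1cc([C@H](O)[C@H](CO)c2cc(C(=O)OC)cc(OC)c2OCc2ccccc2)ccc1OCc1ccccc1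
F7 | step 19 | methyl 4-(benzyloxy)-3-[(1R,2S)-1-(4-benzyloxy-3-methoxyphenyl)-3-(tert-butyldimethylsilyloxy)-1-hydroxypropan-2-yl]-5-methoxybenzoate | COc1cc([C@H](O)[C@H](CO[Si](C)(C)C(C)(C)C)c2cc(C(=O)OC)cc(OC)c2OCc2ccccc2)ccc1OCc1ccccc1
F8 | step 19 | methyl 4-(benzyloxy)-3-[(2S)-1-(4-benzyloxy-3-methoxyphenyl)-3-(tert-butyldimethylsilyloxy)-1-oxopropan-2-yl]-5-methoxybenzoate | COc1cc(C(=O)[C@H](CO[Si](C)(C)C(C)(C)C)c2cc(C(=O)OC)cc(OC)c2OCc2ccccc2)ccc1OCc1ccccc1
F9 | step 19 | methyl 4-(benzyloxy)-3-[(1S,2S)-1-(4-benzyloxy-3-methoxyphenyl)-3-(tert-butyldimethylsilyloxy)-1-hydroxypropan-2-yl]-5-methoxybenzoate | COc1cc([C@@H](O)[C@H](CO[Si](C)(C)C(C)(C)C)c2cc(C(=O)OC)cc(OC)c2OCc2ccccc2)ccc1OCc1ccccc1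
F10 | step 6 | methyl 8-methoxy-2-[3-methoxy-4-(pivaloyloxy)phenyl]-4-oxochromane-6-carboxylate (racemic) | COC(=O)c1cc(OC)c2c(c1)C(=O)CC(c1ccc(OC(=O)C(C)(C)C)c(OC)c1)O2
F11 | step 6 | methyl (2S,4S)-4-hydroxy-8-methoxy-2-[3-methoxy-4-(pivaloyloxy)phenyl]chromane-6-carboxylate | COC(=O)c1cc(OC)c2c(c1)[C@@H](O)C[C@@H](c1ccc(OC(=O)C(C)(C)C)c(OC)c1)O2
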